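**Retrosynthetic overview**

1. Numbering (kauranoid): ring A is C1(=O)–C2=C3–C4(CH3)2–C5(H)(C6H2OH)–C10; the six-membered lactone is C7(=O)–O–C20H2–C10–C9–C8; ring C is C8–C9–C11–C12–C13–C14; ring D is C8–C15(=O)–C16(C17H2OH)–C13–C14.
2. Late disconnections: C16–C17 (aldol with formaldehyde), C13–C16 (palladium-mediated cycloalkenylation of the C15 enol silane, ring D), and C8–C14/C9–C11 (Diels–Alder addition of butadiene to the C8-acetyl C8=C9 lactone, ring C).
3. Key disconnection: C3–C4 of ring A. The enabling feature is the ring A array C1(=O)–C2=C3–C4(CH3)2–C5–C6–O: C4 is a gem-dimethyl carbon that can be a tertiary radical (from an isopropenyl group on C5), C3 is the β-carbon of the C1 enone, and both are β-positions of the C1/C6 1,6-dioxygen pair, two acceptor carbons that a radical union can join. Addition of the C4 radical to a C1 ynone should give ring A, the quaternary C4 and the C2=C3 enone in one operation.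
4. The open-chain precursor comes from one butyrolactone (C1 = lactone carbonyl, C6 = lactone CH2O, isopropenyl on C5). The C5 substituent steers two α-alkylations at C10 (the C9–C8–C7 chain, then C20), which gives the cis C6/C20 relation of ring A; the six-membered lactone is then closed, and acetylide opening of the five-membered lactone releases the C1 ynone and the C6 hydroxyl together.
5. Ring order: five-membered lactone (temporary) → six-membered lactone → ring A (key step) → ring C → ring D.

Key step: step 8

Assumption: the (S)-BINAP complex is taken to deliver the (4S)-lactone 3, as in the analogous additions to cyclic enones; should the sense be opposite, the (R)-ligand is used.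

**Route**

Step 1
Reactants: 1 furan-2(5H)-one; 2 isopropenylboronic acid pinacol ester
Product: 3 (4S)-4-(prop-1-en-2-yl)oxolan-2-one
Conditions: [Rh(OH)(cod)]2 (2.5 mol %), (S)-BINAP (6 mol %), KOH (0.5 equiv), dioxane/H2O, 60 °C
Reagents that add atoms: none
Why: Rhodium-catalysed asymmetric 1,4-addition of an alkenylboron reagent to an unsaturated lactone (Hayashi–Miyaura reaction), in which the chiral bisphosphine selects one enantiotopic face of the β-carbon and sets C5.

Step 2
Reactants: 3 (4S)-4-(prop-1-en-2-yl)oxolan-2-one; 4 2-(2-bromoethyl)-1,3-dioxolane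
Product: 6 (3R,4S)-3-[2-(1,3-dioxolan-2-yl)ethyl]-4-(prop-1-en-2-yl)oxolan-2-one, via lithium enolate 5 (not isolated)
Conditions: LiN(i-Pr)2, THF, −78 °C; then 4, DMPU, −78 → −20 °C
Reagents that add atoms: none
Why: Lactone enolate alkylation that brings in C9–C8–C7 with C7 masked as an acetal (no acidic hydrogen for step 3); the chain enters anti to the C5 isopropenyl group, a C10 configuration that step 3 erases.

Step 3
Reactants: 6 (3R,4S)-3-[2-(1,3-dioxolan-2-yl)ethyl]-4-(prop-1-en-2-yl)oxolan-2-one
Product: 8 (3S,4R)-3-[2-(1,3-dioxolan-2-yl)ethyl]-3-(hydroxymethyl)-4-(prop-1-en-2-yl)oxolan-2-one, via lithium enolate 7 (not isolated)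
Conditions: LiN(i-Pr)2, THF, −78 °C; then CH2O (gas), −78 °C; AcOH
Reagents that add atoms: formaldehyde, C=O
Why: Aldol hydroxymethylation of the fully substituted lactone enolate, in which formaldehyde attacks the face anti to the C5 isopropenyl group, so that C20 ends trans to C4 and the C9 chain cis to it, the C10 configuration of the target.

Step 4
Reactants: 8 (3S,4R)-3-[2-(1,3-dioxolan-2-yl)ethyl]-3-(hydroxymethyl)-4-(prop-1-en-2-yl)oxolan-2-one
Product: 9 (4R,5S)-8-hydroxy-4-(prop-1-en-2-yl)-2,7-dioxaspiro[4.5]decan-1-one (lactol, both epimers at the hemiacetal carbon)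
Conditions: 2 M HCl, THF, 0 °C → rt
Reagents that add atoms: water, O
Why: Acid-catalysed acetal hydrolysis, after which the C7 aldehyde is trapped by the C20 hydroxyl as the six-membered lactol; the dilute acid should leave the isopropenyl group and the lactone intact.

Step 5
Reactants: 9 lactol
Product: 10 (4R,5S)-4-(prop-1-en-2-yl)-2,7-dioxaspiro[4.5]decane-1,8-dione
Conditions: TEMPO (10 mol %), PhI(OAc)2 (1.2 equiv), CH2Cl2, rt
Reagents that add atoms: none
Why: Oxoammonium (TEMPO) oxidation of a lactol to the lactone, which closes the C7(=O)–O–C20 ring without touching a stereocentre.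

Step 6
Reactants: 10 (4R,5S)-4-(prop-1-en-2-yl)-2,7-dioxaspiro[4.5]decane-1,8-dione
Product: 13 (5S)-5-[(2R)-1-hydroxy-3-methylbut-3-en-2-yl]-5-(prop-2-ynoyl)oxan-2-one (open form, in equilibrium with its five-membered lactol), via lithium enolate 11 (not isolated), via dilithium lactolate 12 (not isolated)
Conditions: LiN(i-Pr)2 (1.05 equiv), THF, −78 °C; then HC≡CLi (from acetylene and n-BuLi, 1.5 equiv), −78 → −40 °C; AcOH, −78 °C
Reagents that add atoms: lithium acetylide, [Li]C#C
Why: Addition of a lithium acetylide to a lactone (ynone synthesis) with the enolisable six-membered lactone protected in the flask as its enolate; the five-membered lactone has no α-hydrogen and is the only electrophilic carbonyl left, and the tetrahedral lithium lactolate resists a second addition.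

Step 7
Reactants: 13 hydroxy ynone
Product: 14 (5S)-5-[(2R)-1-(tert-butyldimethylsilyloxy)-3-methylbut-3-en-2-yl]-5-(prop-2-ynoyl)oxan-2-one
Conditions: TBSOTf, 2,6-lutidine, CH2Cl2, −78 °C
Reagents that add atoms: tert-butyldimethylsilyl trifluoromethanesulfonate, CC(C)(C)[Si](C)(C)OS(=O)(=O)C(F)(F)F
Why: Silylation of the primary C6 hydroxyl with a hindered, non-nucleophilic base (a nucleophilic amine would add to the ynone), which also removes the hydroxy ketone/lactol equilibrium.

Step 8
Reactants: 14 silyl-protected isopropenyl ynone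
Product: 15 (6S,11R)-11-[(tert-butyldimethylsilyloxy)methyl]-10,10-dimethyl-2-oxaspiro[5.5]undec-8-ene-3,7-dione
Conditions: Fe(acac)3 (0.3 equiv), Ph(i-PrO)SiH2 (2 equiv), THF/i-PrOH, 0 °C → rt, degassed
Reagents that add atoms: none
Why: Proposed new method: an iron hydride formed from Fe(acac)3 and the silane should transfer a hydrogen atom to the CH2 terminus of the isopropenyl group (Markovnikov hydrogen-atom transfer), the tertiary C4 radical should add to C3, the terminal β-carbon of the C1 ynone, and the α-keto vinyl radical at C2 should be quenched by hydrogen-atom or electron/proton transfer to give the C2=C3 enone directly; the closest known reactions are the iron/silane hydrogen-atom-transfer reductive coupling of unactivated alkenes with enones (Giese type) and tin hydride-mediated 6-endo cyclisations of alkyl radicals onto ynones, the ynone acceptor under hydrogen-atom-transfer conditions being the assumed part. Ring A, the only ring closed, is formed in the 6-endo-dig mode (C4, C5, C10, C1, C2, C3). No new stereocentre is created (C4 carries two methyl groups), and C5 and C10, set in steps 1 and 3, are not adjacent to a radical or anionic centre and are retained. The step needs 6-endo over 5-exo closure, which the polarisation of the ynone should secure: the nucleophilic tertiary radical attacks the unsubstituted, electrophilic C3 and gives a conjugated radical, whereas attack at C2 is polarity-mismatched. It also needs hydrogen-atom transfer to the electron-rich 1,1-disubstituted alkene rather than to the alkyne, the normal chemoselectivity of such metal hydrides, and over-reduction of the product enone is limited by the neopentyl position of C3 and a small excess of silane. The bond formed joins two carbons of like (acceptor) polarity, C3 and C4, the two β-positions of the C1/C6 dioxygen pattern.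

Step 9
Reactants: 15 ring A spiro lactone
Product: 17 (6S,11R)-4-acetyl-11-[(tert-butyldimethylsilyloxy)methyl]-10,10-dimethyl-2-oxaspiro[5.5]undec-8-ene-3,7-dione (C8-acetyl lactone, keto/enol and C8 epimers), via lithium enolate 16 (not isolated)
Conditions: LiN(i-Pr)2 (1.1 equiv), THF, −78 °C; then MeC(O)N(OMe)Me, −78 → 0 °C; AcOH
Reagents that add atoms: N-methoxy-N-methylacetamide, CC(=O)N(C)OC
Why: Claisen-type C-acylation of the lactone enolate by a Weinreb amide, whose stable tetrahedral adduct prevents O-acylation and double addition; the ring A enone has no enolisable hydrogen, so only C8 is deprotonated, and the acetyl group brings in C15 and C16.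

Step 10
Reactants: 17 C8-acetyl lactone
Product: 20 (6S,11R)-4-acetyl-11-[(tert-butyldimethylsilyloxy)methyl]-10,10-dimethyl-2-oxaspiro[5.5]undeca-4,8-diene-3,7-dione, via selenide 18 (not isolated), via selenoxide 19 (not isolated)
Conditions: PhSeCl, pyridine, CH2Cl2, 0 °C; then 30 % H2O2, 0 °C → rt; used at once
Reagents that add atoms: none
Why: α-Selenenylation of the β-keto lactone followed by selenoxide syn-elimination, in which only C9 offers a β-hydrogen, so the doubly activated C8=C9 double bond should form.

Step 11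
Reactants: 20 C8-acetyl C8=C9 lactone; 21 buta-1,3-diene
Product: 22 Diels–Alder adduct: (5R,8S,9S,10S) cis-fused lactone/cyclohexene with acetyl on the quaternary C8, C12=C13 double bond, ring A and the C6 silyl ether unchanged
Conditions: ZnCl2 (1.5 equiv), 21 (excess), CH2Cl2, sealed tube, 0 °C → rt
Reagents that add atoms: none
Why: Lewis acid-promoted Diels–Alder reaction of a 2-acyl-2-enoate-type dienophile, in which suprafacial addition makes the C8–C14 and C9–C11 bonds cis and the diene approaches the face of C8=C9 flanked by the flat C1 carbonyl, anti to C5 with its CH2OTBS arm, which sets C8 and C9 relative to C10.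

Step 12
Reactants: 22 Diels–Alder adduct
Product: 23 C15 tert-butyldimethylsilyl enol ether of 22 (C15(OSi)=C16H2)
Conditions: TBSOTf, Et3N, CH2Cl2, 0 °C
Reagents that add atoms: tert-butyldimethylsilyl trifluoromethanesulfonate, CC(C)(C)[Si](C)(C)OS(=O)(=O)C(F)(F)F
Why: Soft enolisation of the methyl ketone, the only enolisable carbonyl (C8 is quaternary and the ring A enone has no α- or γ-hydrogen), should give the terminal enol silane.

Step 13
Reactants: 23 enol silane
Product: 24 (5R,8S,9S,10S,13R)-6-(tert-butyldimethylsilyloxy)-1,15-dioxo-17-nor-6,7-secokaura-2,11-dien-7,20-olide (bicyclo[3.2.1]octenone, kauranoid numbering)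
Conditions: Pd(OAc)2 (10 mol %), O2 (1 atm), DMSO, 45 °C
Reagents that add atoms: none
Why: Cycloalkenylation of a silyl enol ether by divalent palladium (Saegusa-type oxidative cyclisation), in which C16 adds 5-exo to C13 of the ring C alkene on the face that carries the C8 substituent and β-hydride elimination gives the C11=C12 alkene, the bridge geometry fixing C13.

Step 14
Reactants: 24 bicyclooctenone
Product: 25 (5R,8S,9S,10S,13R)-6-(tert-butyldimethylsilyloxy)-1,15-dioxo-17-nor-6,7-secokaur-2-en-7,20-olide
Conditions: H2 (1 atm), RhCl(PPh3)3 (5 mol %), benzene/EtOH, rt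
Reagents that add atoms: none
Why: Homogeneous hydrogenation with the rhodium chloride tris(phosphine) catalyst should reduce the isolated cis-disubstituted C11=C12 alkene and leave the conjugated C2=C3 enone, which is flanked by the quaternary C4.

Step 15
Reactants: 25 saturated keto lactone
Product: 27 (5R,8S,9S,10S,13R,16R)-6-(tert-butyldimethylsilyloxy)-17-hydroxy-1,15-dioxo-6,7-secokaur-2-en-7,20-olide, via lithium enolate 26 (not isolated)
Conditions: LiN(i-Pr)2 (1.05 equiv), THF, −78 °C; then CH2O (gas), −78 °C; AcOH, −78 °C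
Reagents that add atoms: formaldehyde, C=O
Why: Aldol hydroxymethylation of the C15 ketone, which can enolise only toward C16 (C8 is quaternary); formaldehyde should add on the exo face of the two-carbon bridge, away from the C9–C11–C12 bridge, to give the exo CH2OH (16R), which is also the more stable epimer.

Step 16
Reactants: 27 silyl-protected target
Product: 28 target, (5R,8S,9S,10S,13R,16R)-6,17-dihydroxy-1,15-dioxo-6,7-secokaur-2-en-7,20-olide
Conditions: HF·pyridine, THF/pyridine, 0 °C
Reagents that add atoms: none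
Why: Fluoride-mediated desilylation under weakly acidic conditions, which should avoid retro-aldol cleavage or β-elimination of the C16 hydroxymethyl ketone.

**Compound list**

1 | furan-2(5H)-one | O=C1C=CCO1 | starting material
2 | isopropenylboronic acid pinacol ester | CC(=C)B1OC(C)(C)C(C)(C)O1 | starting material
3 | (4S)-4-(prop-1-en-2-yl)oxolan-2-one | O=C1C[C@@H](C(C)=C)CO1 | intermediate
4 | 2-(2-bromoethyl)-1,3-dioxolane | BrCCC1OCCO1 | starting material
5 | lithium enolate of 3 (formed in the flask) | [Li]OC1=C[C@@H](C(C)=C)CO1 | intermediate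
6 | (3R,4S)-3-[2-(1,3-dioxolan-2-yl)ethyl]-4-(prop-1-en-2-yl)oxolan-2-one | O=C1[C@H](CCC2OCCO2)[C@@H](C(C)=C)CO1 | intermediate
7 | lithium enolate of 6 (formed in the flask) | [Li]OC1=C(CCC2OCCO2)[C@@H](C(C)=C)CO1 | intermediate
8 | (3S,4R)-3-[2-(1,3-dioxolan-2-yl)ethyl]-3-(hydroxymethyl)-4-(prop-1-en-2-yl)oxolan-2-one | O=C1[C@@](CO)(CCC2OCCO2)[C@@H](C(C)=C)CO1 | intermediate
9 | (4R,5S)-8-hydroxy-4-(prop-1-en-2-yl)-2,7-dioxaspiro[4.5]decan-1-one (lactol) | O=C1[C@]2(COC(O)CC2)[C@@H](C(C)=C)CO1 | intermediate
10 | (4R,5S)-4-(prop-1-en-2-yl)-2,7-dioxaspiro[4.5]decane-1,8-dione | O=C1[C@]2(COC(=O)CC2)[C@@H](C(C)=C)CO1 | intermediate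
11 | lithium enolate of the six-membered lactone of 10 (formed in the flask) | O=C1[C@]2(COC(O[Li])=CC2)[C@@H](C(C)=C)CO1 | intermediate
12 | dilithium lactolate, acetylide adduct of 11 (formed in the flask) | C#CC1(O[Li])[C@]2(COC(O[Li])=CC2)[C@@H](C(C)=C)CO1 | intermediate
13 | (5S)-5-[(2R)-1-hydroxy-3-methylbut-3-en-2-yl]-5-(prop-2-ynoyl)oxan-2-one | C#CC(=O)[C@]1(COC(=O)CC1)[C@@H](C(C)=C)CO | intermediate
14 | (5S)-5-[(2R)-1-(tert-butyldimethylsilyloxy)-3-methylbut-3-en-2-yl]-5-(prop-2-ynoyl)oxan-2-one | C#CC(=O)[C@]1(COC(=O)CC1)[C@@H](C(C)=C)CO[Si](C)(C)C(C)(C)C | intermediate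
15 | (6S,11R)-11-[(tert-butyldimethylsilyloxy)methyl]-10,10-dimethyl-2-oxaspiro[5.5]undec-8-ene-3,7-dione | CC1(C)C=CC(=O)[C@]2(COC(=O)CC2)[C@@H]1CO[Si](C)(C)C(C)(C)C | intermediate
16 | lithium enolate of 15 (formed in the flask) | CC1(C)C=CC(=O)[C@]2(COC(O[Li])=CC2)[C@@H]1CO[Si](C)(C)C(C)(C)C | intermediate
17 | (6S,11R)-4-acetyl-11-[(tert-butyldimethylsilyloxy)methyl]-10,10-dimethyl-2-oxaspiro[5.5]undec-8-ene-3,7-dione | CC1(C)C=CC(=O)[C@]2(COC(=O)C(C(C)=O)C2)[C@@H]1CO[Si](C)(C)C(C)(C)C | intermediate
18 | 4-(phenylselanyl) derivative of 17 (formed in the flask) | CC1(C)C=CC(=O)[C@]2(COC(=O)C([Se]c3ccccc3)(C(C)=O)C2)[C@@H]1CO[Si](C)(C)C(C)(C)C | intermediate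
19 | selenoxide of 18 (formed in the flask) | CC1(C)C=CC(=O)[C@]2(COC(=O)C([Se](=O)c3ccccc3)(C(C)=O)C2)[C@@H]1CO[Si](C)(C)C(C)(C)C | intermediate
20 | (6S,11R)-4-acetyl-11-[(tert-butyldimethylsilyloxy)methyl]-10,10-dimethyl-2-oxaspiro[5.5]undeca-4,8-diene-3,7-dione | CC1(C)C=CC(=O)[C@]2(COC(=O)C(C(C)=O)=C2)[C@@H]1CO[Si](C)(C)C(C)(C)C | intermediate
21 | buta-1,3-diene | C=CC=C | starting material
22 | Diels–Alder adduct, (5R,8S,9S,10S), C8-acetyl, C12=C13 | CC1(C)C=CC(=O)[C@]2(COC(=O)[C@]3(CC=CC[C@H]32)C(C)=O)[C@@H]1CO[Si](C)(C)C(C)(C)C | intermediate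
23 | C15 tert-butyldimethylsilyl enol ether of 22 | CC1(C)C=CC(=O)[C@]2(COC(=O)[C@]3(CC=CC[C@H]32)C(=C)O[Si](C)(C)C(C)(C)C)[C@@H]1CO[Si](C)(C)C(C)(C)C | intermediate
24 | (5R,8S,9S,10S,13R)-6-(tert-butyldimethylsilyloxy)-1,15-dioxo-17-nor-6,7-secokaura-2,11-dien-7,20-olide | CC1(C)C=CC(=O)[C@]2(COC(=O)[C@@]34C[C@@H](C=C[C@H]32)CC4=O)[C@@H]1CO[Si](C)(C)C(C)(C)C | intermediate
25 | (5R,8S,9S,10S,13R)-6-(tert-butyldimethylsilyloxy)-1,15-dioxo-17-nor-6,7-secokaur-2-en-7,20-olide | CC1(C)C=CC(=O)[C@]2(COC(=O)[C@@]34C[C@@H](CC[C@H]32)CC4=O)[C@@H]1CO[Si](C)(C)C(C)(C)C | intermediate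
26 | lithium enolate of 25 (C15–C16, formed in the flask) | CC1(C)C=CC(=O)[C@]2(COC(=O)[C@@]34C[C@@H](CC[C@H]32)C=C4O[Li])[C@@H]1CO[Si](C)(C)C(C)(C)C | intermediate
27 | (5R,8S,9S,10S,13R,16R)-6-(tert-butyldimethylsilyloxy)-17-hydroxy-1,15-dioxo-6,7-secokaur-2-en-7,20-olide | CC1(C)C=CC(=O)[C@]2(COC(=O)[C@@]34C[C@@H](CC[C@H]32)[C@H](CO)C4=O)[C@@H]1CO[Si](C)(C)C(C)(C)C | intermediate
28 | (5R,8S,9S,10S,13R,16R)-6,17-dihydroxy-1,15-dioxo-6,7-secokaur-2-en-7,20-olide | CC1(C)C=CC(=O)[C@]2(COC(=O)[C@@]34C[C@@H](CC[C@H]32)[C@H](CO)C4=O)[C@@H]1CO | target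

**Step count and risks**

Total steps: 16. Longest linear sequence: 16 steps (from furan-2(5H)-one 1).

Step 8 (proposed method). The tertiary radical may be reduced before it cyclises (net hydrogenation of the isopropenyl group), or the ynone may be reduced or hydrosilylated faster than hydrogen-atom transfer to the alkene occurs. The fallback uses known chemistry, sets out from 14 and comes back at 15. Semi-hydrogenation of the ynone (H2, Pd/CaCO3 poisoned with Pb(OAc)2, quinoline) should give the vinyl ketone F1. The established iron/silane hydrogen-atom-transfer Giese cyclisation onto an enone (Fe(acac)3, PhSiH3, EtOH/ethylene glycol, 60 °C; 6-endo-trig at the CH2 terminus) should then give the saturated ring A ketone F2. Dehydrogenation with IBX (DMSO, 70 °C), possible only toward C2–C3 because C10 is quaternary, returns 15.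

Step 6. Enolate protection of the six-membered lactone may be incomplete, so that the acetylide attacks the less hindered lactone, or the lactolate may open and take up a second acetylide. The fallback sets out from lactol 9 and comes back at 14; it removes the need to tell two lactones apart. Lactol 9 is converted (MeOH, PPTS) into the cyclic methyl acetal F3, in which the five-membered lactone is the only carbonyl group. Lithium acetylide then gives the hydroxy ynone acetal F4, and TBSOTf/2,6-lutidine gives the silyl ether F5. Mild hydrolysis (PPTS, acetone/H2O) gives the lactol F6, and TEMPO/PhI(OAc)2 oxidation gives 14.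

Step 13. Regiocontrol may be poor (6-endo closure at C12 to a bicyclo[2.2.2]octanone), or the enol silane may be protodesilylated back to 22 before carbopalladation. The fallback sets out from 22 and comes back at 24; it replaces the oxidative cyclisation by an enolate alkylation. Epoxidation of the ring C alkene (mCPBA, CH2Cl2, expected on the face away from the C8 acetyl group) should give the C12–C13 epoxide F7. The C16 enolate (LiN(i-Pr)2, THF, −78 → 0 °C) should open it 5-exo at C13 with inversion to give the C12 hydroxy bicyclo[3.2.1]octanone F8. Syn-dehydration with methyl N-(triethylammoniumsulfonyl)carbamate (Burgess reagent), possible only toward C11 because C13 is a bridgehead, gives 24.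

**Further compounds**

F1 | step 8 | (5S)-5-[(2R)-1-(tert-butyldimethylsilyloxy)-3-methylbut-3-en-2-yl]-5-(prop-2-enoyl)oxan-2-one (vinyl ketone) | C=CC(=O)[C@]1(COC(=O)CC1)[C@@H](C(C)=C)CO[Si](C)(C)C(C)(C)C
F2 | step 8 | (6S,11R)-11-[(tert-butyldimethylsilyloxy)methyl]-10,10-dimethyl-2-oxaspiro[5.5]undecane-3,7-dione (saturated ring A ketone) | CC1(C)CCC(=O)[C@]2(COC(=O)CC2)[C@@H]1CO[Si](C)(C)C(C)(C)C
F3 | step 6 | (4R,5S)-8-methoxy-4-(prop-1-en-2-yl)-2,7-dioxaspiro[4.5]decan-1-one (methyl acetal of 9) | O=C1[C@]2(COC(OC)CC2)[C@@H](C(C)=C)CO1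
F4 | step 6 | 1-{(3S)-3-[(2R)-1-hydroxy-3-methylbut-3-en-2-yl]-6-methoxyoxan-3-yl}prop-2-yn-1-one | C#CC(=O)[C@]1(COC(OC)CC1)[C@@H](C(C)=C)CO
F5 | step 6 | tert-butyldimethylsilyl ether of F4 | C#CC(=O)[C@]1(COC(OC)CC1)[C@@H](C(C)=C)CO[Si](C)(C)C(C)(C)C
F6 | step 6 | lactol from F5 (6-hydroxyoxane) | C#CC(=O)[C@]1(COC(O)CC1)[C@@H](C(C)=C)CO[Si](C)(C)C(C)(C)C
F7 | step 13 | C12–C13 epoxide of 22 (epoxide configuration not drawn, expected anti to the C8 acetyl group) | CC1(C)C=CC(=O)[C@]2(COC(=O)[C@]3(CC4OC4C[C@H]32)C(C)=O)[C@@H]1CO[Si](C)(C)C(C)(C)C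
F8 | step 13 | C12 hydroxy derivative of 25 (C12 configuration not drawn, hydroxyl trans to the new C13–C16 bond) | CC1(C)C=CC(=O)[C@]2(COC(=O)[C@@]34C[C@@H](C(O)C[C@H]32)CC4=O)[C@@H]1CO[Si](C)(C)C(C)(C)C
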